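**Plan**

Locants are those of the decahydronaphthalene core: C1 carries the propanoic acid chain, C2 the isopropylidene, C4a–H and C8a–CH3 are the ring fusion, C5 carries CH3 and ArCH2, C6 carries CH3.
Retrosynthesis: the isopropylidene goes back to a C2 acetyl group (enol triflate, methyl coupling); then C2–C3 and C4a–C8a are cut together, which opens both rings to an acyclic keto-enal; its C1–C8a bond is cut to an alkenylboronate and ethyl (E)-6-oxohept-4-enoate; the chain comes from oxidative opening of a 2-benzyl-2,3-dimethylcyclohexanone.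
Enabling feature: C8a is a 1,1-disubstituted alkene carbon (its =CH2 becomes the angular methyl) lying 1,6 to the β-carbon C4a of an (E)-enal (C4a=C4–C3HO), and C2 is the α-CH2 of a methyl ketone lying 1,6 to the aldehyde carbon C3, so a tertiary radical at C8a plus the enolisable C2 act as a 1,3-bis-nucleophile toward the enal as a 1,3-bis-electrophile.
Forward: the ring C4a,C5–C8,C8a (carrying ArCH2) closes first by 6-exo radical addition, then the ring C1–C4,C4a,C8a by aldol condensation, in the same flask.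
Stereochemistry: C6 from Cu-catalysed asymmetric methyl addition to 2-methylcyclohexenone, C5 from anti-benzylation of the resulting enolate, C1 from Rh/BINAP conjugate addition, C8a and C4a from the chair transition state of the radical closure.

Key step: step 13

Remark: Ar = 5-methoxy-2-(methoxymethoxy)-3-methylphenyl. Compounds 1, 5, 6 and 8 are taken as commercial. Ligand enantiomers are those that give the configurations drawn; the (S)-BINAP assignment in step 11 is by analogy with aryl additions to (E)-enones and should be confirmed on a model. Dialdehyde 13 is used crude.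

**Route**

Step 1
Reactants: 1 4-methoxy-2-methylphenol
Product: 2 4-methoxy-1-(methoxymethoxy)-2-methylbenzene
Conditions: MOMCl, i-Pr2NEt, CH2Cl2, 0 °C → rt
Reagents that add atoms: chloromethyl methyl ether (COCCl)
Why: O-alkylation of the phenol gives the MOM acetal, which directs the next lithiation and should survive every basic and organometallic step that follows.

Step 2
Reactants: 2 4-methoxy-1-(methoxymethoxy)-2-methylbenzene
Product: 3 [5-methoxy-2-(methoxymethoxy)-3-methylphenyl]methanol
Conditions: n-BuLi, TMEDA, Et2O, 0 °C; then (CH2O)n, −78 °C → rt; H2O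
Reagents that add atoms: formaldehyde from paraformaldehyde (C=O)
Why: Directed ortho-metalation: OMOM is the strongest director and has one free ortho position, and the aryllithium is hydroxymethylated by formaldehyde.

Step 3
Reactants: 3 [5-methoxy-2-(methoxymethoxy)-3-methylphenyl]methanol
Product: 4 1-(bromomethyl)-5-methoxy-2-(methoxymethoxy)-3-methylbenzene
Conditions: CBr4, PPh3, CH2Cl2, 0 °C
Reagents that add atoms: carbon tetrabromide (BrC(Br)(Br)Br)
Why: Appel bromination runs under neutral conditions and should spare the acid-labile MOM acetal.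

Step 4
Reactants: 5 ethyl pent-4-enoate; 6 but-3-en-2-one
Product: 7 ethyl (4E)-6-oxohept-4-enoate
Conditions: Hoveyda–Grubbs II (2 mol%), excess 6, CH2Cl2, 40 °C
Reagents that add atoms: none
Why: Olefin cross-metathesis of a terminal alkene with an electron-poor vinyl ketone should give the (E)-enone selectively with loss of ethene.

Step 5
Reactants: 8 2-methylcyclohex-2-en-1-one; 4 1-(bromomethyl)-5-methoxy-2-(methoxymethoxy)-3-methylbenzene
Product: 10 (2S,3R)-2-(ArCH2)-2,3-dimethylcyclohexan-1-one, via magnesium enolate 9 (not isolated)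
Conditions: MeMgBr, Cu(OTf)2 (5 mol%), chiral NHC precursor (6 mol%), Et2O, −30 °C; then 4, DMPU, −30 °C → rt
Reagents that add atoms: methylmagnesium bromide (C[Mg]Br)
Why: Cu-catalysed asymmetric conjugate addition sets the tertiary methyl centre by catalyst control, and the tetrasubstituted magnesium enolate is benzylated anti to that β-methyl group (tandem conjugate addition–enolate alkylation), which should give the quaternary centre with the two methyls cis.

Step 6
Reactants: 10 (2S,3R)-2-(ArCH2)-2,3-dimethylcyclohexan-1-one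
Product: 11 (2S,3R)-2-(ArCH2)-6-hydroxy-2,3-dimethylcyclohexan-1-one (C6 epimers)
Conditions: LDA, THF, −78 °C; then 2-(benzenesulfonyl)-3-phenyloxaziridine, −78 °C; H2O
Reagents that add atoms: 2-(benzenesulfonyl)-3-phenyloxaziridine (O=S(=O)(N1OC1c1ccccc1)c1ccccc1)
Why: The ketone can enolise only toward its CH2 side because the other α-carbon is quaternary, so Davis enolate oxidation should be regiospecific; the carbinol configuration is lost in step 7.

Step 7
Reactants: 11 (2S,3R)-2-(ArCH2)-6-hydroxy-2,3-dimethylcyclohexan-1-one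
Product: 13 (2S,3R)-2-(ArCH2)-2,3-dimethylhexanedial, via cyclohexane-1,2-diol 12 (not isolated)
Conditions: NaBH4, MeOH, 0 °C; then NaIO4, THF/H2O (pH 7), rt
Reagents that add atoms: none
Why: Borohydride reduction to the vicinal diol and periodate glycol cleavage open the ring between the former carbonyl carbon and the hydroxylated carbon without touching either stereocentre, giving one α-quaternary and one unhindered aldehyde.

Step 8
Reactants: 13 (2S,3R)-2-(ArCH2)-2,3-dimethylhexanedial
Product: 14 (2S,3R)-2-(ArCH2)-2,3-dimethylhept-6-ynal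
Conditions: (MeO)2P(O)CHN2 (1.05 equiv), KOt-Bu, THF, −78 → −30 °C
Reagents that add atoms: dimethyl (diazomethyl)phosphonate (COP(=O)(OC)C=[N+]=[N-])
Why: Seyferth–Gilbert homologation: at −78 °C the reagent anion should add to the unhindered primary aldehyde much faster than to the neopentyl aldehyde next to the quaternary carbon.

Step 9
Reactants: 14 (2S,3R)-2-(ArCH2)-2,3-dimethylhept-6-ynal
Product: 15 2-[(3S,4R)-3-(ArCH2)-3,4-dimethyloct-1-en-7-yn-1-yl]-1,3-dioxolane (E/Z mixture)
Conditions: (1,3-dioxolan-2-ylmethyl)PPh3Br, KOt-Bu, THF, 0 → 50 °C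
Reagents that add atoms: (1,3-dioxolan-2-ylmethyl)triphenylphosphonium bromide ([Br-].C(C1OCCO1)[P+](c1ccccc1)(c1ccccc1)c1ccccc1)
Why: Wittig two-carbon homologation of the non-enolisable aldehyde installs the enal in acetal-protected form so that it survives steps 10 and 11; the alkene geometry is corrected in step 12.

Step 10
Reactants: 15 2-[(3S,4R)-3-(ArCH2)-3,4-dimethyloct-1-en-7-yn-1-yl]-1,3-dioxolane
Product: 17 2-[(5R,6S)-6-(ArCH2)-8-(1,3-dioxolan-2-yl)-5,6-dimethylocta-1,7-dien-2-yl]-4,4,5,5-tetramethyl-1,3,2-dioxaborolane, via alkenylalane 16 (not isolated)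
Conditions: Ni(dppp)Cl2 (3 mol%), DIBAL-H, THF, 0 → 22 °C; then MeOBpin, 0 → 60 °C
Reagents that add atoms: 2-methoxy-4,4,5,5-tetramethyl-1,3,2-dioxaborolane (COB1OC(C)(C)C(C)(C)O1)
Why: Ni(dppp)-catalysed hydroalumination of a terminal alkyne is α-selective, and Al-to-B exchange should give the 1,1-disubstituted alkenylboronate.

Step 11
Reactants: 17 2-[(5R,6S)-6-(ArCH2)-8-(1,3-dioxolan-2-yl)-5,6-dimethylocta-1,7-dien-2-yl]-4,4,5,5-tetramethyl-1,3,2-dioxaborolane; 7 ethyl (4E)-6-oxohept-4-enoate
Product: 18 ethyl (4R,8R,9S)-9-(ArCH2)-11-(1,3-dioxolan-2-yl)-8,9-dimethyl-5-methylidene-4-(2-oxopropyl)undec-10-enoate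
Conditions: [Rh(cod)OH]2 (3 mol%), (S)-BINAP, K3PO4 (aq.), dioxane/H2O, 40 °C
Reagents that add atoms: none
Why: Hayashi–Miyaura Rh-catalysed asymmetric conjugate addition of an alkenylboron reagent to an acyclic (E)-enone; the BINAP–Rh complex selects the enone face, so the new centre (the future C1) is set by the catalyst regardless of the remote centres.

Step 12
Reactants: 18 ethyl (4R,8R,9S)-9-(ArCH2)-11-(1,3-dioxolan-2-yl)-8,9-dimethyl-5-methylidene-4-(2-oxopropyl)undec-10-enoate
Product: 19 ethyl (4R,8R,9S,10E)-9-(ArCH2)-8,9-dimethyl-5-methylidene-11-oxo-4-(2-oxopropyl)undec-10-enoate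
Conditions: oxalic acid (aq.), THF, rt
Reagents that add atoms: water (O)
Why: Mild acid hydrolysis of the vinyl dioxolane unmasks the enal, which should equilibrate to the (E)-isomer, while the aryl MOM ether and the 1,1-disubstituted alkene survive.

Step 13
Reactants: 19 ethyl (4R,8R,9S,10E)-9-(ArCH2)-8,9-dimethyl-5-methylidene-11-oxo-4-(2-oxopropyl)undec-10-enoate
Product: 21 ethyl 3-[(1S,4aR,5S,6R,8aR)-2-acetyl-5-(ArCH2)-5,6,8a-trimethyl-1,4,4a,5,6,7,8,8a-octahydronaphthalen-1-yl]propanoate, via keto-aldehyde 20 (not isolated)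
Conditions: Fe(acac)3 (30 mol%), PhSiH3, EtOH, 60 °C, 0.02 M; then NaOEt, EtOH, 0 → 50 °C, same flask
Reagents that add atoms: none
Why: An iron hydride formed from Fe(acac)3 and PhSiH3 transfers H• to the CH2 terminus of the 1,1-disubstituted alkene, which creates the angular methyl and a tertiary radical at C8a; this nucleophilic radical adds 6-exo-trig to the enal β-carbon C4a, and reduction and protonation of the α-formyl radical give keto-aldehyde 20 (closest known type: Fe-mediated reductive radical conjugate addition of alkenes to enones and enals). Ethoxide then closes the second ring by 6-(enolexo)-exo-trig aldol addition of the ketone α-CH2 (C2) to the aldehyde carbon C3 and E1cB dehydration to the conjugated acetylcyclohexene (intramolecular aldol condensation of a 1,7-keto aldehyde). At C8a, the chair transition state has the C6 methyl equatorial, hence the C5 methyl axial and ArCH2 equatorial, and the radical carbon should turn its large C1 branch equatorial and its methyl axial, syn to the C5 methyl. At C4a, the enal should sit pseudo-equatorial with the small C5 methyl eclipsing the vinylic C–H (least allylic strain) and be attacked anti to ArCH2, so H-4a ends anti to the C8a methyl and the fusion is trans; C1 is carried over from 19. The step needs hydrogen-atom transfer at the electron-rich alkene and not at the enal, and an aldol that joins C2 to C3 and not the aldehyde α-carbon to the ketone: the aldehyde is the better electrophile, the competing nucleophilic carbon is attached to C4a between two quaternary carbons, and under ethoxide any wrong-sense aldol adduct (including one from the iron enolate) should revert by retro-aldol while dehydration to the enone drains the equilibrium.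

Step 14
Reactants: 21 ethyl 3-[(1S,4aR,5S,6R,8aR)-2-acetyl-5-(ArCH2)-5,6,8a-trimethyl-1,4,4a,5,6,7,8,8a-octahydronaphthalen-1-yl]propanoate
Product: 23 ethyl 3-[(1S,4aR,5S,6R,8aR)-5-(ArCH2)-5,6,8a-trimethyl-2-{1-[(trifluoromethanesulfonyl)oxy]ethylidene}decahydronaphthalen-1-yl]propanoate (E/Z mixture), via triethylsilyl enol ether 22 (not isolated)
Conditions: RhCl(PPh3)3 (2 mol%), Et3SiH, PhMe, 50 °C; evaporate; then CsF, PhNTf2, DME, rt
Reagents that add atoms: N-phenylbis(trifluoromethanesulfonimide) (O=S(=O)(N(c1ccccc1)S(=O)(=O)C(F)(F)F)C(F)(F)F)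
Why: Rh-catalysed 1,4-hydrosilylation of the enone with a monohydrosilane gives the tetrasubstituted silyl enol ether regiospecifically, and fluoride-induced O-triflation traps that enolate without a base or nucleophile that could attack the ester.

Step 15
Reactants: 23 ethyl 3-[(1S,4aR,5S,6R,8aR)-5-(ArCH2)-5,6,8a-trimethyl-2-{1-[(trifluoromethanesulfonyl)oxy]ethylidene}decahydronaphthalen-1-yl]propanoate
Product: 24 ethyl 3-[(1S,4aR,5S,6R,8aR)-5-(ArCH2)-5,6,8a-trimethyl-2-(propan-2-ylidene)decahydronaphthalen-1-yl]propanoate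
Conditions: Me2CuLi, Et2O/THF, −20 → 0 °C
Reagents that add atoms: lithium dimethylcuprate ([Li+].C[Cu-]C)
Why: Cuprate coupling of a vinyl triflate replaces OTf by methyl at a fixed alkene position, so the tetrasubstituted isopropylidene should form without double-bond migration, and both triflate geometries give the same product.

Step 16
Reactants: 24 ethyl 3-[(1S,4aR,5S,6R,8aR)-5-(ArCH2)-5,6,8a-trimethyl-2-(propan-2-ylidene)decahydronaphthalen-1-yl]propanoate
Product: 26 3-[(1S,4aR,5S,6R,8aR)-5-[(2-hydroxy-5-methoxy-3-methylphenyl)methyl]-5,6,8a-trimethyl-2-(propan-2-ylidene)decahydronaphthalen-1-yl]propanoic acid, via MOM-protected acid 25 (not isolated)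
Conditions: LiOH, THF/H2O, rt; then 3 M HCl to pH 1, 45 °C
Reagents that add atoms: lithium hydroxide ([Li+].[OH-])
Why: Saponification of the ethyl ester is followed in the same flask by acidic hydrolysis of the aryl MOM acetal, under dilute aqueous acid that should not protonate the tetrasubstituted alkene.

**Compound list**

1 | 4-methoxy-2-methylphenol | COc1ccc(O)c(C)c1 | starting material
2 | 4-methoxy-1-(methoxymethoxy)-2-methylbenzene | COCOc1ccc(OC)cc1C | intermediate
3 | [5-methoxy-2-(methoxymethoxy)-3-methylphenyl]methanol (ArCH2OH) | COCOc1c(C)cc(OC)cc1CO | intermediate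
4 | 1-(bromomethyl)-5-methoxy-2-(methoxymethoxy)-3-methylbenzene (ArCH2Br) | COCOc1c(C)cc(OC)cc1CBr | intermediate
5 | ethyl pent-4-enoate | C=CCCC(=O)OCC | starting material
6 | but-3-en-2-one | CC(=O)C=C | starting material
7 | ethyl (4E)-6-oxohept-4-enoate | CCOC(=O)CC/C=C/C(C)=O | intermediate
8 | 2-methylcyclohex-2-en-1-one | CC1=CCCCC1=O | starting material
9 | bromomagnesium (3R)-2,3-dimethylcyclohex-1-en-1-olate (formed in the flask) | C[C@@H]1CCCC(O[Mg]Br)=C1C | intermediate
10 | (2S,3R)-2-(ArCH2)-2,3-dimethylcyclohexan-1-one (methyls cis) | COCOc1c(C)cc(OC)cc1C[C@]1(C)C(=O)CCC[C@H]1C | intermediate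
11 | (2S,3R)-2-(ArCH2)-6-hydroxy-2,3-dimethylcyclohexan-1-one (C6 epimers) | COCOc1c(C)cc(OC)cc1C[C@]1(C)C(=O)C(O)CC[C@H]1C | intermediate
12 | (3S,4R)-3-(ArCH2)-3,4-dimethylcyclohexane-1,2-diol (carbinol epimers, formed in the flask) | COCOc1c(C)cc(OC)cc1C[C@]1(C)C(O)C(O)CC[C@H]1C | intermediate
13 | (2S,3R)-2-(ArCH2)-2,3-dimethylhexanedial | COCOc1c(C)cc(OC)cc1C[C@](C)(C=O)[C@H](C)CCC=O | intermediate
14 | (2S,3R)-2-(ArCH2)-2,3-dimethylhept-6-ynal | COCOc1c(C)cc(OC)cc1C[C@](C)(C=O)[C@H](C)CCC#C | intermediate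
15 | 2-[(3S,4R)-3-(ArCH2)-3,4-dimethyloct-1-en-7-yn-1-yl]-1,3-dioxolane (E/Z mixture) | COCOc1c(C)cc(OC)cc1C[C@](C)(C=CC1OCCO1)[C@H](C)CCC#C | intermediate
16 | diisobutyl[(5R,6S)-6-(ArCH2)-8-(1,3-dioxolan-2-yl)-5,6-dimethylocta-1,7-dien-2-yl]alumane (formed in the flask) | COCOc1c(C)cc(OC)cc1C[C@](C)(C=CC1OCCO1)[C@H](C)CCC(=C)[Al](CC(C)C)CC(C)C | intermediate
17 | 2-[(5R,6S)-6-(ArCH2)-8-(1,3-dioxolan-2-yl)-5,6-dimethylocta-1,7-dien-2-yl]-4,4,5,5-tetramethyl-1,3,2-dioxaborolane | COCOc1c(C)cc(OC)cc1C[C@](C)(C=CC1OCCO1)[C@H](C)CCC(=C)B1OC(C)(C)C(C)(C)O1 | intermediate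
18 | ethyl (4R,8R,9S)-9-(ArCH2)-11-(1,3-dioxolan-2-yl)-8,9-dimethyl-5-methylidene-4-(2-oxopropyl)undec-10-enoate | COCOc1c(C)cc(OC)cc1C[C@](C)(C=CC1OCCO1)[C@H](C)CCC(=C)[C@H](CCC(=O)OCC)CC(C)=O | intermediate
19 | ethyl (4R,8R,9S,10E)-9-(ArCH2)-8,9-dimethyl-5-methylidene-11-oxo-4-(2-oxopropyl)undec-10-enoate | COCOc1c(C)cc(OC)cc1C[C@](C)(/C=C/C=O)[C@H](C)CCC(=C)[C@H](CCC(=O)OCC)CC(C)=O | intermediate
20 | ethyl (4R)-4-[(1S,2R,3S,4R)-3-(ArCH2)-1,3,4-trimethyl-2-(2-oxoethyl)cyclohexyl]-6-oxoheptanoate (formed in the flask) | COCOc1c(C)cc(OC)cc1C[C@]1(C)[C@@H](CC=O)[C@](C)([C@H](CCC(=O)OCC)CC(C)=O)CC[C@H]1C | intermediate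
21 | ethyl 3-[(1S,4aR,5S,6R,8aR)-2-acetyl-5-(ArCH2)-5,6,8a-trimethyl-1,4,4a,5,6,7,8,8a-octahydronaphthalen-1-yl]propanoate | COCOc1c(C)cc(OC)cc1C[C@]1(C)[C@H]2CC=C(C(C)=O)[C@@H](CCC(=O)OCC)[C@]2(C)CC[C@H]1C | intermediate
22 | ethyl 3-[(1S,4aR,5S,6R,8aR)-5-(ArCH2)-5,6,8a-trimethyl-2-{1-[(triethylsilyl)oxy]ethylidene}decahydronaphthalen-1-yl]propanoate (E/Z, formed in the flask) | COCOc1c(C)cc(OC)cc1C[C@]1(C)[C@H]2CCC(=C(C)O[Si](CC)(CC)CC)[C@@H](CCC(=O)OCC)[C@]2(C)CC[C@H]1C | intermediate
23 | ethyl 3-[(1S,4aR,5S,6R,8aR)-5-(ArCH2)-5,6,8a-trimethyl-2-{1-[(trifluoromethanesulfonyl)oxy]ethylidene}decahydronaphthalen-1-yl]propanoate (E/Z) | COCOc1c(C)cc(OC)cc1C[C@]1(C)[C@H]2CCC(=C(C)OS(=O)(=O)C(F)(F)F)[C@@H](CCC(=O)OCC)[C@]2(C)CC[C@H]1C | intermediate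
24 | ethyl 3-[(1S,4aR,5S,6R,8aR)-5-(ArCH2)-5,6,8a-trimethyl-2-(propan-2-ylidene)decahydronaphthalen-1-yl]propanoate | COCOc1c(C)cc(OC)cc1C[C@]1(C)[C@H]2CCC(=C(C)C)[C@@H](CCC(=O)OCC)[C@]2(C)CC[C@H]1C | intermediate
25 | 3-[(1S,4aR,5S,6R,8aR)-5-(ArCH2)-5,6,8a-trimethyl-2-(propan-2-ylidene)decahydronaphthalen-1-yl]propanoic acid (lithium salt in the flask) | COCOc1c(C)cc(OC)cc1C[C@]1(C)[C@H]2CCC(=C(C)C)[C@@H](CCC(=O)O)[C@]2(C)CC[C@H]1C | intermediate
26 | 3-[(1S,4aR,5S,6R,8aR)-5-[(2-hydroxy-5-methoxy-3-methylphenyl)methyl]-5,6,8a-trimethyl-2-(propan-2-ylidene)decahydronaphthalen-1-yl]propanoic acid | COc1cc(C)c(O)c(C[C@]2(C)[C@H]3CCC(=C(C)C)[C@@H](CCC(=O)O)[C@]3(C)CC[C@H]2C)c1 | target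

**Summary**

Total step count: 16. Longest linear sequence: 15 steps (steps 1–3, then 5–16); step 4 is a one-step side branch.

Three steps most likely to fail:

1. Step 13. The 6-exo radical closure may show poor facial selectivity at the enal β-carbon (cis ring fusion), and the iron enolate may be captured by the methyl ketone before it is protonated. Fallback, from 19 back to the route at 21: the two events are run separately and the ring-fusion hydrogen is set by hydrogenation instead of by the radical closure. 19 is cyclised with Fe(acac)3/PhSiH3 alone and keto-aldehyde 20 is isolated as a mixture of epimers at the ring-fusion CH. Amine-catalysed α-selenenylation of the aldehyde (N-(phenylselanyl)phthalimide, pyrrolidine cat.), which should leave the methyl ketone alone, gives the α-phenylselanyl aldehyde F1. NaIO4 oxidation and selenoxide syn-elimination give the exocyclic enal F2, in which that carbon is trigonal. H2 over Pd/C should add from the face opposite the two syn-axial methyl groups and return 20 as the trans-configured epimer, which NaOEt/EtOH closes to 21.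

2. Step 8. The dialdehyde may undergo intramolecular aldol cyclisation under the basic conditions, or the reagent may attack both aldehydes. Fallback, from 11 back to the route at 14: the two carbonyls are told apart by oxidation level instead of by hindrance. Pb(OAc)4 in MeOH/benzene cleaves ketol 11 to the aldehyde methyl ester F3; Ohira–Bestmann homologation (K2CO3, MeOH) gives the alkyne ester F4; LiAlH4 gives the neopentyl alcohol F5; Dess–Martin periodinane oxidises it to 14.

3. Step 14. The hindered enone may undergo 1,2- instead of 1,4-hydrosilylation, and O-triflation of the tetrasubstituted enolate may be incomplete. Fallback, from 21 back to the route at 24 (by-passing 23): MeMgBr/CeCl3 at −78 °C adds to the ketone much faster than to the ethyl ester and gives the tertiary allylic alcohol F6. Burgess reagent dehydrates it toward a methyl group, the only β-hydrogens available, to the 2-substituted 1,3-diene F7. (η6-Naphthalene)Cr(CO)3-catalysed 1,4-hydrogenation of the s-cis diene adds H2 across its ends and leaves the tetrasubstituted isopropylidene alkene of 24.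

Further compounds
F1 | step 13 | ethyl (4R)-4-[3-(ArCH2)-1,3,4-trimethyl-2-[2-oxo-1-(phenylselanyl)ethyl]cyclohexyl]-6-oxoheptanoate (α-phenylselanyl derivative of 20; epimers at ring C2 and at the Se-bearing carbon) | COCOc1c(C)cc(OC)cc1C[C@]1(C)C(C(C=O)[Se]c2ccccc2)[C@](C)([C@H](CCC(=O)OCC)CC(C)=O)CC[C@H]1C
F2 | step 13 | ethyl (4R)-4-[3-(ArCH2)-1,3,4-trimethyl-2-(2-oxoethylidene)cyclohexyl]-6-oxoheptanoate (E/Z; other centres as in 20) | COCOc1c(C)cc(OC)cc1C[C@]1(C)C(=CC=O)[C@](C)([C@H](CCC(=O)OCC)CC(C)=O)CC[C@H]1C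
F3 | step 8 | methyl (2S,3R)-2-(ArCH2)-2,3-dimethyl-6-oxohexanoate | COCOc1c(C)cc(OC)cc1C[C@](C)(C(=O)OC)[C@H](C)CCC=O
F4 | step 8 | methyl (2S,3R)-2-(ArCH2)-2,3-dimethylhept-6-ynoate | COCOc1c(C)cc(OC)cc1C[C@](C)(C(=O)OC)[C@H](C)CCC#C
F5 | step 8 | (2S,3R)-2-(ArCH2)-2,3-dimethylhept-6-yn-1-ol | COCOc1c(C)cc(OC)cc1C[C@](C)(CO)[C@H](C)CCC#C
F6 | step 14 | ethyl 3-[(1S,4aR,5S,6R,8aR)-5-(ArCH2)-2-(2-hydroxypropan-2-yl)-5,6,8a-trimethyl-1,4,4a,5,6,7,8,8a-octahydronaphthalen-1-yl]propanoate | COCOc1c(C)cc(OC)cc1C[C@]1(C)[C@H]2CC=C(C(C)(C)O)[C@@H](CCC(=O)OCC)[C@]2(C)CC[C@H]1C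
F7 | step 14 | ethyl 3-[(1S,4aR,5S,6R,8aR)-5-(ArCH2)-5,6,8a-trimethyl-2-(prop-1-en-2-yl)-1,4,4a,5,6,7,8,8a-octahydronaphthalen-1-yl]propanoate | COCOc1c(C)cc(OC)cc1C[C@]1(C)[C@H]2CC=C(C(C)=C)[C@@H](CCC(=O)OCC)[C@]2(C)CC[C@H]1C
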